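The butenolide (numbered O1, C2=O, C3–OH, C4–ring B, C5) is cut at O1–C5 and at the bond from the exocyclic CH2 to ring A. The route exploits the fact that quaternary C5 holds both the lactone oxygen and a ring A benzyl carbon, which is what addition of an aryl group and a carboxylate across the terminal alkene of a C3=C4–C5=CH2 diene leaves behind. One palladium-catalysed Heck/Tsuji–Trost cascade therefore joins ring A iodide 18 to acid 14, making both bonds, the ring and the (S)-C5 centre. Acid 14 is a MOM-protected (2E)-2-alkoxy-3-aryl-4-methoxycarbonylpenta-2,4-dienoic acid whose CO2H is cis to the acrylate unit.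

Key step: step 12

Remarks on the chemistry (assumptions and design choices):
- Ring A is the 4-hydroxy-3-prenylbenzyl ring and ring B the 3,4-dihydroxy-5-prenylphenyl ring. The target SMILES encodes S at C5 (CIP order O1 > CO2Me > C4 > CH2Ar); C5 is C2 in the furanone names below.
- Which antipode of the chiral ligand gives the S series in step 12 cannot be predicted with confidence. Both antipodes are assumed available and the choice is fixed in the first screen (assignment by ECD or X-ray of a derivative).
- The free cis-dienoic acid can lactonise onto its own acrylate in the six-ring sense. It is therefore carried as a 2-(trimethylsilyl)ethyl ester, which is inert to the Stille conditions and orthogonal to the methyl ester, and is unmasked cold immediately before the key step.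
- Ring B starts from the benzoate, not the aldehyde, so that the allylboron reagent of step 2 meets no aldehyde and the carbonyl is already at the level needed for step 5.

Step 1
Reactants: 1 methyl 3-bromo-4,5-dihydroxybenzoate
Product: 2 methyl 3-bromo-4,5-bis(methoxymethoxy)benzoate
Conditions: MOMCl (2.6 equiv), iPr2NEt (3 equiv), CH2Cl2, 0 °C to rt
Reagents that add atoms: chloromethyl methyl ether, COCCl
Why: Williamson-type O-alkylation of both catechol hydroxyls by the α-chloro ether is fast under amine base and leaves the ester and the aryl bromide untouched.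

Step 2
Reactants: 2 methyl 3-bromo-4,5-bis(methoxymethoxy)benzoate; 3 4,4,5,5-tetramethyl-2-(3-methylbut-2-en-1-yl)-1,3,2-dioxaborolane (prenylboronic acid pinacol ester)
Product: 4 methyl 3,4-bis(methoxymethoxy)-5-(3-methylbut-2-en-1-yl)benzoate
Conditions: Pd(OAc)2 (2 mol %), t-BuXPhos (4 mol %), aq K3PO4, MeCN, 70 °C
Reagents that add atoms: none
Why: Suzuki–Miyaura coupling of an allylboronate in which the bulky biarylphosphine lets the allylpalladium settle at its primary terminus before reductive elimination, so the linear prenyl group should be delivered while ester and MOM acetals are inert.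

Step 3
Reactants: 5 methyl glycolate (methyl 2-hydroxyacetate)
Product: 6 methyl 2-(methoxymethoxy)acetate
Conditions: MOMCl (1.2 equiv), iPr2NEt (1.5 equiv), CH2Cl2, 0 °C to rt
Reagents that add atoms: chloromethyl methyl ether, COCCl
Why: the same acetal-forming O-alkylation protects the primary alcohol with the group that later becomes the C3 enol ether.

Step 4
Reactants: 6 methyl 2-(methoxymethoxy)acetate; 7 2-(trimethylsilyl)ethanol
Product: 8 2-(trimethylsilyl)ethyl 2-(methoxymethoxy)acetate
Conditions: Bu2SnO (5 mol %), 7 (1.5 equiv), toluene, reflux, MeOH removed over 4 Å sieves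
Reagents that add atoms: none
Why: tin-catalysed transesterification under neutral conditions is driven by removal of methanol and spares the MOM acetal and the β-silylethyl group.

Step 5
Reactants: 4 methyl 3,4-bis(methoxymethoxy)-5-(3-methylbut-2-en-1-yl)benzoate; 8 2-(trimethylsilyl)ethyl 2-(methoxymethoxy)acetate
Product: 9 2-(trimethylsilyl)ethyl 3-[3,4-bis(methoxymethoxy)-5-(3-methylbut-2-en-1-yl)phenyl]-2-(methoxymethoxy)-3-oxopropanoate (racemic)
Conditions: 8 (2.3 equiv), LiN(iPr)2 (2.2 equiv), THF, −78 °C; then 4, −78 to −10 °C; AcOH quench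
Reagents that add atoms: none
Why: crossed Claisen condensation in which the fully preformed, chelated glycolate enolate is the only donor and the non-enolisable benzoate the only acceptor, the product being drawn off as its stabilised enolate (hence two equivalents of enolate); the C2 centre forms racemic and is erased in step 6.

Step 6
Reactants: 9 2-(trimethylsilyl)ethyl 3-[3,4-bis(methoxymethoxy)-5-(3-methylbut-2-en-1-yl)phenyl]-2-(methoxymethoxy)-3-oxopropanoate
Product: 10 2-(trimethylsilyl)ethyl (2E)-3-[3,4-bis(methoxymethoxy)-5-(3-methylbut-2-en-1-yl)phenyl]-2-(methoxymethoxy)-3-[(trifluoromethanesulfonyl)oxy]prop-2-enoate (TfO cis to the ester)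
Conditions: NaH (1.2 equiv), Et2O, 0 °C; Tf2O (1.1 equiv), −78 to 0 °C
Reagents that add atoms: trifluoromethanesulfonic anhydride, O=S(=O)(OS(=O)(=O)C(F)(F)F)C(F)(F)F
Why: enol triflation of a β-keto ester in which sodium bridges the ketone and ester oxygens in a six-membered chelate in the weakly coordinating solvent, so the ketone oxygen should be sulfonylated on the side of the ester (geometry to be checked by NOE/HMBC).

Step 7
Reactants: 11 methyl propiolate
Product: 12 methyl 2-(tributylstannyl)prop-2-enoate
Conditions: Bu3SnH (1.05 equiv), Pd(PPh3)4 (2 mol %), THF, 0 °C to rt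
Reagents that add atoms: tributyltin hydride, CCCC[SnH](CCCC)CCCC
Why: palladium-catalysed syn-hydrostannation of an electron-poor terminal alkyne delivers hydride to the β-carbon and tin to the carbon α to the ester, giving the 1,1-disubstituted stannyl acrylate.

Step 8
Reactants: 10 2-(trimethylsilyl)ethyl (2E)-3-aryl-2-(methoxymethoxy)-3-(triflyloxy)prop-2-enoate (aryl = 3,4-bis(methoxymethoxy)-5-prenylphenyl); 12 methyl 2-(tributylstannyl)prop-2-enoate
Product: 13 2-(trimethylsilyl)ethyl (2E)-3-[3,4-bis(methoxymethoxy)-5-(3-methylbut-2-en-1-yl)phenyl]-4-(methoxycarbonyl)-2-(methoxymethoxy)penta-2,4-dienoate (silyl ester cis to the acrylate unit)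
Conditions: Pd(PPh3)4 (10 mol %), CuI (20 mol %), LiCl (3 equiv), DMF, 45 °C
Reagents that add atoms: none
Why: Stille coupling with copper co-catalysis, in which tin-to-copper transfer makes up for the low nucleophilicity of the α-stannyl acrylate and oxidative addition and reductive elimination both retain alkene geometry, so the acrylate takes the place of TfO cis to the ester.

Step 9
Reactants: 13 2-(trimethylsilyl)ethyl (2E)-3-[3,4-bis(methoxymethoxy)-5-(3-methylbut-2-en-1-yl)phenyl]-4-(methoxycarbonyl)-2-(methoxymethoxy)penta-2,4-dienoate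
Product: 14 (2E)-3-[3,4-bis(methoxymethoxy)-5-(3-methylbut-2-en-1-yl)phenyl]-4-(methoxycarbonyl)-2-(methoxymethoxy)penta-2,4-dienoic acid (CO2H cis to the acrylate unit)
Conditions: Bu4NF (1.5 equiv), THF, 0 °C; cold aq HCl to pH 3; crude acid used at once
Reagents that add atoms: none
Why: fluoride-induced β-elimination of the 2-(trimethylsilyl)ethyl ester frees the carboxylate without hydroxide, so the methyl ester, the MOM acetals and the alkene geometry are kept, and prompt use forestalls six-ring lactonisation onto the acrylate.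

Step 10
Reactants: 15 4-iodophenol; 16 prenyl bromide (1-bromo-3-methylbut-2-ene)
Product: 17 4-iodo-2-(3-methylbut-2-en-1-yl)phenol
Conditions: NaH (1.0 equiv), toluene, 0 °C to rt; 16 (1.0 equiv), rt
Reagents that add atoms: none
Why: ortho C-alkylation of the sodium phenoxide contact ion pair in a non-polar solvent, where sodium shields oxygen and the para position is blocked by iodine, so SN2 attack on prenyl bromide should come from the ortho carbon (the O-prenyl ether is removed by chromatography).

Step 11
Reactants: 17 4-iodo-2-(3-methylbut-2-en-1-yl)phenol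
Product: 18 4-iodo-1-(methoxymethoxy)-2-(3-methylbut-2-en-1-yl)benzene
Conditions: MOMCl (1.3 equiv), iPr2NEt (1.6 equiv), CH2Cl2, 0 °C to rt
Reagents that add atoms: chloromethyl methyl ether, COCCl
Why: Williamson-type MOM protection caps the phenol so that no phenoxide competes for the allylpalladium in step 12.

Step 12
Reactants: 14 (2E)-3-[3,4-bis(methoxymethoxy)-5-(3-methylbut-2-en-1-yl)phenyl]-4-(methoxycarbonyl)-2-(methoxymethoxy)penta-2,4-dienoic acid; 18 4-iodo-1-(methoxymethoxy)-2-(3-methylbut-2-en-1-yl)benzene
Product: 19 methyl (2S)-3-[3,4-bis(methoxymethoxy)-5-(3-methylbut-2-en-1-yl)phenyl]-4-(methoxymethoxy)-2-{[4-(methoxymethoxy)-3-(3-methylbut-2-en-1-yl)phenyl]methyl}-5-oxo-2,5-dihydrofuran-2-carboxylate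
Conditions: Pd2(dba)3·CHCl3 (5 mol %), H8-BINOL-derived phosphoramidite (12 mol %), Ag2CO3 (1 equiv), 18 (1.3 equiv), toluene, 40 °C, dark
Reagents that add atoms: none
Why: Proposed new method: oxidative addition of iodide 18 to ligated zerovalent palladium, iodide abstraction by silver and binding of the carboxylate of 14 give an arylpalladium carboxylate that inserts the acrylate-type C5=CH2 bond with aryl going to CH2 (Heck step) and palladium to C5, where it is held as an η3-allyl over C5–C4–C3 that is also an ester enolate. The cis carboxylate then forms the O1–C5 bond (Tsuji–Trost step) and releases zerovalent palladium; the five-membered ring closes in the endo sense with respect to the allyl unit, C3=C4 staying inside the ring, and attack at C3 is excluded because it would give an α-lactone. The closest known reaction types are the enantioselective Heck/Tsuji–Trost 1,2-difunctionalisation of 1,3-dienes with aryl halides and O- or N-nucleophiles and the palladium-catalysed aryl iodide coupling–lactonisation of 2,3-allenoic acids, which shows the same endo lactone closure; new here are the quaternary, ester-bearing allyl terminus and a carboxylate carried on the diene itself. The C5 stereocentre is set by the chiral phosphoramidite on palladium: the two facial isomers of the allyl complex can interconvert through the η1 C5-bound or O-bound enolate form, so the ligand decides which face of C5 receives O1, and the antipode that gives (S)-19 is taken. The step needs C–O bond formation to outrun β-hydride loss toward the new benzylic CH2 and needs insertion at the acrylate only; the first is secured by the η3-allyl binding and the chelating cis carboxylate fixed by the E geometry of 14, the second by the fact that the trisubstituted prenyl alkenes and the tetrasubstituted C3=C4 bond are poor Heck acceptors.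

Step 13
Reactants: 19 methyl (2S)-3-[3,4-bis(methoxymethoxy)-5-(3-methylbut-2-en-1-yl)phenyl]-4-(methoxymethoxy)-2-{[4-(methoxymethoxy)-3-(3-methylbut-2-en-1-yl)phenyl]methyl}-5-oxo-2,5-dihydrofuran-2-carboxylate
Product: 21 methyl (2S)-3-[3,4-dihydroxy-5-(3-methylbut-2-en-1-yl)phenyl]-4-hydroxy-2-{[4-hydroxy-3-(3-methylbut-2-en-1-yl)phenyl]methyl}-5-oxo-2,5-dihydrofuran-2-carboxylate (target CNP0460191.1), via tetrakis(trimethylsilyl) ether 20 (not isolated)
Conditions: Me3SiOTf (8 equiv), 2,2'-bipyridyl (12 equiv), CH2Cl2, 0 °C to rt; then H2O, rt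
Reagents that add atoms: none
Why: silyl triflate/bipyridyl cleavage of MOM ethers, in which each acetal is turned into a silyl ether while bipyridyl traps the methoxymethyl cation and buffers the medium, so no Brønsted acid meets the ortho-prenyl phenols (no chroman formation) and the silyl ethers hydrolyse on adding water; the quaternary C5 centre cannot epimerise.

Compound list
1 | methyl 3-bromo-4,5-dihydroxybenzoate | COC(=O)c1cc(O)c(O)c(Br)c1 | starting material
2 | methyl 3-bromo-4,5-bis(methoxymethoxy)benzoate | COC(=O)c1cc(OCOC)c(OCOC)c(Br)c1 | intermediate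
3 | 4,4,5,5-tetramethyl-2-(3-methylbut-2-en-1-yl)-1,3,2-dioxaborolane | CC(C)=CCB1OC(C)(C)C(C)(C)O1 | starting material
4 | methyl 3,4-bis(methoxymethoxy)-5-(3-methylbut-2-en-1-yl)benzoate | COC(=O)c1cc(OCOC)c(OCOC)c(CC=C(C)C)c1 | intermediate
5 | methyl glycolate | COC(=O)CO | starting material
6 | methyl 2-(methoxymethoxy)acetate | COCOCC(=O)OC | intermediate
7 | 2-(trimethylsilyl)ethanol | C[Si](C)(C)CCO | starting material
8 | 2-(trimethylsilyl)ethyl 2-(methoxymethoxy)acetate | COCOCC(=O)OCC[Si](C)(C)C | intermediate
9 | 2-(trimethylsilyl)ethyl 3-[3,4-bis(methoxymethoxy)-5-(3-methylbut-2-en-1-yl)phenyl]-2-(methoxymethoxy)-3-oxopropanoate (racemic) | COCOC(C(=O)OCC[Si](C)(C)C)C(=O)c1cc(OCOC)c(OCOC)c(CC=C(C)C)c1 | intermediate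
10 | 2-(trimethylsilyl)ethyl (2E)-3-[3,4-bis(methoxymethoxy)-5-(3-methylbut-2-en-1-yl)phenyl]-2-(methoxymethoxy)-3-[(trifluoromethanesulfonyl)oxy]prop-2-enoate | C[Si](C)(C)CCOC(=O)/C(OCOC)=C(\OS(=O)(=O)C(F)(F)F)c1cc(OCOC)c(OCOC)c(CC=C(C)C)c1 | intermediate
11 | methyl propiolate | C#CC(=O)OC | starting material
12 | methyl 2-(tributylstannyl)prop-2-enoate | C=C(C(=O)OC)[Sn](CCCC)(CCCC)CCCC | intermediate
13 | 2-(trimethylsilyl)ethyl (2E)-3-[3,4-bis(methoxymethoxy)-5-(3-methylbut-2-en-1-yl)phenyl]-4-(methoxycarbonyl)-2-(methoxymethoxy)penta-2,4-dienoate | C[Si](C)(C)CCOC(=O)/C(OCOC)=C(\C(=C)C(=O)OC)c1cc(OCOC)c(OCOC)c(CC=C(C)C)c1 | intermediate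
14 | (2E)-3-[3,4-bis(methoxymethoxy)-5-(3-methylbut-2-en-1-yl)phenyl]-4-(methoxycarbonyl)-2-(methoxymethoxy)penta-2,4-dienoic acid | OC(=O)/C(OCOC)=C(\C(=C)C(=O)OC)c1cc(OCOC)c(OCOC)c(CC=C(C)C)c1 | intermediate
15 | 4-iodophenol | Oc1ccc(I)cc1 | starting material
16 | prenyl bromide | CC(C)=CCBr | starting material
17 | 4-iodo-2-(3-methylbut-2-en-1-yl)phenol | Oc1ccc(I)cc1CC=C(C)C | intermediate
18 | 4-iodo-1-(methoxymethoxy)-2-(3-methylbut-2-en-1-yl)benzene | COCOc1ccc(I)cc1CC=C(C)C | intermediate
19 | methyl (2S)-3-[3,4-bis(methoxymethoxy)-5-(3-methylbut-2-en-1-yl)phenyl]-4-(methoxymethoxy)-2-{[4-(methoxymethoxy)-3-(3-methylbut-2-en-1-yl)phenyl]methyl}-5-oxo-2,5-dihydrofuran-2-carboxylate | COC(=O)[C@@]1(Cc2ccc(OCOC)c(CC=C(C)C)c2)OC(=O)C(OCOC)=C1c1cc(OCOC)c(OCOC)c(CC=C(C)C)c1 | intermediate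
20 | tetrakis(trimethylsilyl) ether of the target (all four hydroxyls as Me3SiO, S at the quaternary carbon) | COC(=O)[C@@]1(Cc2ccc(O[Si](C)(C)C)c(CC=C(C)C)c2)OC(=O)C(O[Si](C)(C)C)=C1c1cc(O[Si](C)(C)C)c(O[Si](C)(C)C)c(CC=C(C)C)c1 | intermediate (not isolated)
21 | methyl (2S)-3-[3,4-dihydroxy-5-(3-methylbut-2-en-1-yl)phenyl]-4-hydroxy-2-{[4-hydroxy-3-(3-methylbut-2-en-1-yl)phenyl]methyl}-5-oxo-2,5-dihydrofuran-2-carboxylate | COC(=O)[C@@]1(Cc2ccc(O)c(CC=C(C)C)c2)OC(=O)C(O)=C1c1cc(O)c(O)c(CC=C(C)C)c1 | target

Total step count: 13. Longest linear sequence: 8 steps (1, 2, 5, 6, 8, 9, 12, 13).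

Steps most likely to fail

Step 12 (bears the label Proposed new method). What may go wrong: β-hydride loss from the allylpalladium toward the benzylic CH2 outpacing O1–C5 bond formation, low facial selectivity at C5, or six-ring lactonisation of the carboxylate onto the acrylate before palladium engages. The fallback uses known reactions only, sets out from diester 13 and iodide 18 and comes back to the route at 19. Miyaura borylation of 18 (B2pin2, PdCl2(dppf), KOAc, dioxane, 80 °C) should give 2-[4-(methoxymethoxy)-3-(3-methylbut-2-en-1-yl)phenyl]-4,4,5,5-tetramethyl-1,3,2-dioxaborolane F1. Rhodium-catalysed conjugate addition of F1 to the acrylate CH2 of 13 ([Rh(OH)(cod)]2, aq KOH, dioxane, 50 °C) should give 5-methyl 1-[2-(trimethylsilyl)ethyl] (2Z)-3-[3,4-bis(methoxymethoxy)-5-(3-methylbut-2-en-1-yl)phenyl]-2-(methoxymethoxy)-4-{[4-(methoxymethoxy)-3-(3-methylbut-2-en-1-yl)phenyl]methyl}pent-2-enedioate F2, racemic at the future C5. Deprotonation of F2 at that carbon (KN(SiMe3)2, THF, −78 °C) and Davis hydroxylation with a (camphorsulfonyl)oxaziridine should give the tertiary alkoxide, which closes onto the cis silylethyl ester to give 19. The oxaziridine antipode is chosen for the S series, and any remaining R enantiomer would be removed by preparative chiral-phase HPLC.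

Step 8. What may go wrong: sluggish tin-to-palladium transfer at the crowded tetrasubstituted vinylpalladium, so that protodestannylation of the stannane and decay of the triflate take over. The fallback reverses the polarity of the coupling, sets out from triflate 10 and comes back at 13. Miyaura borylation of 10 (B2pin2, PdCl2(PPh3)2, PPh3, KOPh, toluene, 50 °C) should give 2-(trimethylsilyl)ethyl (2Z)-3-[3,4-bis(methoxymethoxy)-5-(3-methylbut-2-en-1-yl)phenyl]-2-(methoxymethoxy)-3-(4,4,5,5-tetramethyl-1,3,2-dioxaborolan-2-yl)prop-2-enoate F3. Suzuki–Miyaura coupling of F3 with commercial methyl 2-bromoacrylate (Pd(OAc)2, SPhos, K3PO4, THF–H2O, 40 °C) should then give 13 with retention of geometry.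

Step 5. What may go wrong: self-condensation or thermal decay of the glycolate enolate before it acylates on the electron-rich benzoate, leaving the ester unconverted. The fallback goes through the aldehyde oxidation level, sets out from ester 4 and comes back at 9. Reduction (iBu2AlH, CH2Cl2, −78 °C) should give [3,4-bis(methoxymethoxy)-5-(3-methylbut-2-en-1-yl)phenyl]methanol F4, and MnO2 (CH2Cl2, rt) should give 3,4-bis(methoxymethoxy)-5-(3-methylbut-2-en-1-yl)benzaldehyde F5. Aldol addition of the lithium enolate of 8 (LiN(iPr)2, THF, −78 °C) should give 2-(trimethylsilyl)ethyl 3-[3,4-bis(methoxymethoxy)-5-(3-methylbut-2-en-1-yl)phenyl]-3-hydroxy-2-(methoxymethoxy)propanoate F6 as a diastereomer mixture, and Dess–Martin oxidation of F6 should give 9.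

Further compounds
F1 | step 12 | 2-[4-(methoxymethoxy)-3-(3-methylbut-2-en-1-yl)phenyl]-4,4,5,5-tetramethyl-1,3,2-dioxaborolane | COCOc1ccc(B2OC(C)(C)C(C)(C)O2)cc1CC=C(C)C
F2 | step 12 | 5-methyl 1-[2-(trimethylsilyl)ethyl] (2Z)-3-[3,4-bis(methoxymethoxy)-5-(3-methylbut-2-en-1-yl)phenyl]-2-(methoxymethoxy)-4-{[4-(methoxymethoxy)-3-(3-methylbut-2-en-1-yl)phenyl]methyl}pent-2-enedioate (racemic) | COC(=O)C(Cc1ccc(OCOC)c(CC=C(C)C)c1)/C(c1cc(OCOC)c(OCOC)c(CC=C(C)C)c1)=C(/OCOC)C(=O)OCC[Si](C)(C)C
F3 | step 8 | 2-(trimethylsilyl)ethyl (2Z)-3-[3,4-bis(methoxymethoxy)-5-(3-methylbut-2-en-1-yl)phenyl]-2-(methoxymethoxy)-3-(4,4,5,5-tetramethyl-1,3,2-dioxaborolan-2-yl)prop-2-enoate | C[Si](C)(C)CCOC(=O)/C(OCOC)=C(\B1OC(C)(C)C(C)(C)O1)c1cc(OCOC)c(OCOC)c(CC=C(C)C)c1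
F4 | step 5 | [3,4-bis(methoxymethoxy)-5-(3-methylbut-2-en-1-yl)phenyl]methanol | OCc1cc(OCOC)c(OCOC)c(CC=C(C)C)c1
F5 | step 5 | 3,4-bis(methoxymethoxy)-5-(3-methylbut-2-en-1-yl)benzaldehyde | O=Cc1cc(OCOC)c(OCOC)c(CC=C(C)C)c1
F6 | step 5 | 2-(trimethylsilyl)ethyl 3-[3,4-bis(methoxymethoxy)-5-(3-methylbut-2-en-1-yl)phenyl]-3-hydroxy-2-(methoxymethoxy)propanoate (diastereomer mixture) | COCOC(C(=O)OCC[Si](C)(C)C)C(O)c1cc(OCOC)c(OCOC)c(CC=C(C)C)c1
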